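All runs are simulated on assumed constants; noise was put on by code.

- A percentage point of Ze lost is the unit of this reckoning, and the question is how many such points each point of Ym standing costs.

| flask | Ze | Ly | remark | time |
|---|---|---|---|---|
| noon | 1 mM | 1.3 equiv | run made earlier |  |
| summer | 1.5 mM | 1.3 equiv | run made earlier |  |
| flask | 2.0 mM | 1.30 equiv |  | 2.5 min |

| run | time / s | Ze / % | Ym / % |
|---|---|---|---|
| noon | 10.0 | 91.0 | 5.6 |
| noon | 12.0 | 89.1 | 5.2 |
| noon | 15.0 | 89.1 | 6.0 |
| noon | 25.0 | 83.1 | 8.1 |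
| noon | 40.0 | 75.6 | 12.8 |
| noon | 60.0 | 71.3 | 15.7 |
| noon | 90.0 | 66.4 | 15.6 |
| summer | 10.0 | 86.4 | 5.1 |
| summer | 12.0 | 85.7 | 7.5 |
| summer | 15.0 | 83.9 | 8.5 |
| summer | 25.0 | 77.8 | 11.9 |
| summer | 40.0 | 70.8 | 14.4 |
| summer | 60.0 | 67.1 | 15.8 |
| summer | 90.0 | 60.8 | 20.5 |

(each reading ± 1 percentage point)

- the Ze standing at 2.5 min, as a percentage of the Ze charged
- the Ym standing at 2.5 min, as a percentage of the Ze charged
- the Xo standing at 2.5 min, as a percentage of the Ze charged
- the Qo standing at 2.5 min, as a percentage of the Ze charged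

- a reading of Ze is of its free form alone

- Call that cost L: the charged Ze minus c_Ze, over c_Ym, both in percent of the Ze charged. Averaged over the last noon and summer readings, the loss per Ym is 2.03.
- Take the main step first, Ze + Ly giving Ym. Each Ze lost is then one Ym, which makes L equal 1, but the readings stand higher.
- Add the later steps, Ym to Xo and Xo to Qo. These are consecutive products, starting from nothing, so L starts at 1 and climbs with time. Yet at 15.0 s L already reads 1.82 at noon and 1.89 in summer. At 90.0 s it reads 2.15 and 1.91, a drift the scatter can hold.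
- Now the rest. A reading of Ze counts its free form, so bound Ze can stand unread. One bound Ze formed in step with each Ym gives L near 2, from the first readings on.
- The forecast gives Ze 48%, Ym 17%, Xo 25% and Qo 10%, and says of the last two: “Their split is not observed, so this is a guess”.
- This reckoning borrows that Ze and parts from the forecast on the rest. L turns it into Ym of 25.6%. The excess of L over 2, 0.0300, is smaller than the gap of 0.242 between the last noon and summer values of L, so this reckoning puts no figure on Xo plus Qo and, unlike the forecast, expects them to be small beside Ym.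
- At 2.5 min the flask holds Ze 52.6%, Ym 22.8%, Xo 0.754% and Qo 0.0360%.

    Ze + Ly → Ym + Gu (k = 4.50 M⁻¹ s⁻¹)
    Ly + Ym → Xo + Gu (k = 0.870 M⁻¹ s⁻¹)
    Ly + Xo → Qo + Gu (k = 1.90 M⁻¹ s⁻¹)
    Ly + Qo → Ji + Gu (k = 0.430 M⁻¹ s⁻¹)
    Ze + Gu ⇌ Ry, settled at all times (K = 36000 M⁻¹)
    2 Ly → Ja (k = 15.0 M⁻¹ s⁻¹)

- Beside Ym in this flask stands Ry, the bound Ze, at 23.8%. L here comes to 2.08, and the value from the noon and summer runs turns this Ze loss into Ym of 23.3%. The neighbour flask, read at 40 s with the same charges, holds Ze 67.6%; L turns that into Ym of 16.0%, and the neighbour flask holds 15.9%.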